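## Structural features

The target 19 is an achiral diarylmethane: two benzene rings joined only through the methylene carbon C8, with no stereocentre and therefore no neighbouring stereocentres to relate. Ring A carries five contiguous substituents: the hydroxymethyl carbon C7 on C1, C8 on C2, hydroxyls on C3 and C4, and bromine on C5; only C6 bears hydrogen. Ring B is a 1,3,4-trisubstituted phenol (C1' bound to C8, Br on C3', OH on C4'). The fragile elements are the catechol (oxidation to the ortho-quinone), the C7 alcohol para to the C4 hydroxyl (ionisation to a quinone methide under acid or base), the two C–Br bonds (lost under catalytic hydrogenation) and the doubly benzylic C8 (radical halogenation). The real difficulty is ring A: five different groups in a fixed order, C2 wedged between C1 and C3, and two catechol oxygens that must be told apart so that bromine enters at C5 and not at C6. The feature used is the 1,2-relationship of C8 on C2 and oxygen on C3: with C8 at the ketone level this is an ortho-acylphenol, the cyclised enol of a 1,3-diketone C8–C2–C3 whose next carbon C4 already bears oxygen. The other three ring carbons C5, C6 and C1, with C7 at the carboxyl level, correspond to a β-alkoxyvinyl α-keto ester, so ring A can be closed by forming C4–C5 and C1–C2.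

## Logic of the disconnections

19 to 18. No skeletal bond is cut; the two C7–H bonds are traced back to an ester carbonyl. The ester survives every electrophilic and Lewis-acidic step, deactivates C6, and keeps the quinone-methide-prone benzylic alcohol out of the route until the end. The forward step must reduce an ester in the presence of three acidic phenols and two aryl bromides, with a work-up that is not strongly acidic.

18 to 17. The O–CH3 bonds at C3 and C4' are cut. Both ethers fall in one operation. The ring B ether limits ring B to a single ortho bromination, and the C3 ether leaves the free C4 hydroxyl as the dominant director on ring A. The forward step needs an ether cleavage that spares the methyl ester and the C–Br bonds.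

17 to 15 (through 16). The C5–Br and C3'–Br bonds are cut. Both carbons are the innate sites of electrophilic attack: C5 is the only free position ortho or para to the C4 hydroxyl, and C3' is ortho to the ring B methoxy group whose para position is blocked. The gain is bromine-free intermediates that tolerate hydrogenolysis. The forward step must stay ionic (no radical attack at C8), must prefer C5 over C6 (para to the weaker, flanked C3 methoxy group and ortho to the ester), and must stop at two bromines.

15 to 14. The O–benzyl bond at C4 is cut. Benzyl against methyl is what distinguishes O4 from O3, and hydrogenolysis is clean provided no bromine and no reducible ketone is present. This fixes the order: deoxygenate C8 first, debenzylate second, brominate third.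

14 to 12 (through 13). The two C8–H bonds are traced back to the C8 ketone that the ring synthesis delivers. A catalytic hydrogenolysis of this ketone is deliberately avoided: the diarylmethanol formed on the way sits ortho to the C1 ester and would lactonise, so that an acid instead of the ester would result. The forward step must therefore deoxygenate through a cation and not through a free alkoxide.

12 to 11. The O–CH3 bond at C3 is cut. The annulation releases O3 as a free phenol while O4 arrives protected, so one methylation completes the differentiation. The forward step must alkylate a hindered, hydrogen-bonded phenol.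

11 to 5 + 8. The ring A bonds C4–C5 and C1–C2 are cut. This is the ortho-acylphenol retron. A ring with four correctly placed substituents (ester on C1, aroyl on C2, free OH on C3, protected O on C4) falls into two acyclic pieces, and ring B with C8 comes along on the diene. The forward step must pair the diene terminus with the β-carbon of the enone and the central diene carbon with the keto carbonyl, not the reverse.

5 to 4 to 3. Two O–Si bonds are cut in turn. The diketone is activated as its bis(silyl enol ether) in the standard two stages. The demand is deprotonation at C4, the only enolisable position left, O-silylation, and exclusion of moisture.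

3 to 1 + 2. The C2–C3 bond is cut (Claisen retron). The four-carbon diketone carrying ring B and the benzyloxy group comes from two commercial compounds. The ketone enolate must be acylated faster than the ester condenses with itself.

8 to 6 + 7. The bond between future C6 and C1 is cut (acylation of an enol ether). The forward step needs C-acylation at the β-carbon of the enol ether and loss of HCl to the E enone.

## Other disconnections considered

Alternative 1: The two exocyclic bonds of ring A, C1–C7 and C2–C8, are cut together. In the forward direction CsF releases an aryne across C1–C2 from 4-isopropoxy-3-methoxy-2-(trimethylsilyl)phenyl triflate A2. The isocyanide component, tert-butyl isocyanide A4, adds at C1, the position remote from the C3 methoxy group. The C2 aryl anion then adds to 3-bromo-4-methoxybenzaldehyde A3, and the alkoxide closes on the nitrilium carbon to give the racemic imidate A1.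
- In its favour: both benzylic carbons are attached in one convergent step, C7 arrives at the carboxyl level, and ring B arrives with its bromine.
- Against it: the regiodefined tetrasubstituted arene A2 has to be made in several steps, so the substitution problem of ring A is moved into the precursor and not solved. After hydrolysis of A1 to the lactone A5, the C8–O bond must be cut reductively without hydrogen over palladium because of the aryl bromide. The C5 bromine still has to be introduced late, after selective removal of the isopropyl group.
- Comparison: on convergence and on the ring B bromine this plan is the better one. On bond count it is equal (two skeletal bonds), but the ring it closes is taken apart again, whereas the chosen plan builds ring A itself. Both are polar cascades resting on one regiochemical preference (aryne polarisation here, 1,4- before 1,2-addition there). With the steps to A2 included it is not expected to be shorter.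

Alternative 2: Ring B is cut at C1'–C6' and C2'–C3'. In the forward direction the aldehyde methyl 5-bromo-3,4-dimethoxy-2-(3-oxopropyl)benzoate A7 and methyl vinyl ketone A8 undergo amine-catalysed Michael addition and aldol condensation to the racemic cyclohexenone A6. The new six-membered ring of A6 must then be dehydrogenated to the aromatic ring B with its hydroxyl, brominated once, demethylated and reduced.
- In its favour: C8 is a methylene from the start, ring A comes fully substituted with the C5 bromine already in place, and the ring B hydroxyl needs no protecting group.
- Against it: it constructs the ring that can be bought and leaves the hard task, a three-carbon chain on the crowded C2 next to a C5 bromide, to the synthesis of A7. The aromatisation needs an oxidant compatible with an aryl bromide and two benzylic positions. Monobromination of the free para-alkylphenol must stop after one bromine.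
- Comparison: it is better in needing no deoxygenation at C8 and no regiocontrol for the ring A bromine. It is equal in ring and bond count of the key step. It is weaker in strategic value and, with four or five steps to A7 and an extra oxidation, probably longer.

Alternative 3: Ring A is cut at C1–C6. In the forward direction, heating the vinylcyclobutenone A10 (made from dimethyl squarate A11 by two successive organometallic additions and silylation) opens the four-membered ring to a dienylketene. This closes by 6π electrocyclisation and tautomerises to the phenol A9.
- In its favour: the regiochemistry is fixed by the order of additions to A11 and not by a selectivity, C8 is already a methylene, and O3 and O4 are differentiated from the outset.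
- Against it: C1 of A9 emerges bearing a hydroxyl where the target needs carbon, so sulfonate formation and a palladium-catalysed alkoxycarbonylation next to the benzyl group are added. A 4-methoxybenzyl organometallic is prone to homocoupling, and the second addition to the squarate must be regioselective. Only one ring bond is formed in the key step.
- Comparison: it is the better plan in regiochemical certainty and in avoiding the ketone deoxygenation, and equal in oxygen differentiation. After the ester is installed the endgame is the same as in the chosen plan (deprotection at O4, double bromination, demethylation, reduction). The step count is expected to be equal or one to two steps higher.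

Key step: step 5

Remark on the chemistry: ring A atoms are C1–C6, C7 is the hydroxymethyl carbon, C8 the bridging methylene, and ring B atoms are primed. Compound 4 is drawn as one regioisomer of the mono silyl enol ether; the other would converge on the same diene 5.

## Route

Step 1
Reactants: 1 4-methoxyacetophenone; 2 methyl 2-(benzyloxy)acetate
Product: 3 4-(benzyloxy)-1-(4-methoxyphenyl)butane-1,3-dione
Conditions: NaH, THF, 0 °C to rt; then aq. HCl
Reagents that add atoms: none
Why: Crossed Claisen condensation: the sodium enolate of 1 is acylated by the inductively activated α-alkoxy ester 2, and deprotonation of the 1,3-diketone formed drives the equilibrium; adding 2 to the preformed enolate limits its self-condensation.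

Step 2
Reactants: 3 4-(benzyloxy)-1-(4-methoxyphenyl)butane-1,3-dione
Product: 4 (Z)-4-(benzyloxy)-1-(4-methoxyphenyl)-3-(trimethylsilyloxy)but-2-en-1-one
Conditions: TMSCl, Et3N, toluene, rt
Reagents that add atoms: chlorotrimethylsilane, C[Si](C)(C)Cl
Why: O-Silylation of the enolised 1,3-diketone under soft enolisation gives the 3-silyloxy-2-en-1-one, the first stage of the standard preparation of diketone-derived bis(silyl enol ethers); the crude product is used after filtration of the ammonium salt.

Step 3
Reactants: 4 (Z)-4-(benzyloxy)-1-(4-methoxyphenyl)-3-(trimethylsilyloxy)but-2-en-1-one
Product: 5 4-(benzyloxy)-1-(4-methoxyphenyl)-1,3-bis(trimethylsilyloxy)buta-1,3-diene (mixture of enol ether geometries)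
Conditions: LiN(iPr)2, THF, −78 °C; then TMSCl, −78 °C to rt
Reagents that add atoms: chlorotrimethylsilane, C[Si](C)(C)Cl
Why: Kinetic deprotonation at C4, the only enolisable position left (the aryl side has no α-hydrogen), followed by O-silylation of the resulting anion; this is the second stage of the standard preparation of 1,3-bis(silyloxy)-1,3-dienes, and the diene geometry is irrelevant because it is lost on aromatisation.

Step 4
Reactants: 6 ethyl vinyl ether; 7 methyl oxalyl chloride
Product: 8 methyl (E)-4-ethoxy-2-oxobut-3-enoate
Conditions: pyridine, CH2Cl2, 0 °C to rt
Reagents that add atoms: none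
Why: Electrophilic C-acylation of the enol ether at its β-carbon by the very reactive oxalyl monoester chloride, followed by base-assisted loss of HCl (addition–elimination), the usual entry to β-alkoxyvinyl ketones; the E alkene is the thermodynamic product.

Step 5
Reactants: 5 4-(benzyloxy)-1-(4-methoxyphenyl)-1,3-bis(trimethylsilyloxy)buta-1,3-diene; 8 methyl (E)-4-ethoxy-2-oxobut-3-enoate
Product: 11 methyl 4-(benzyloxy)-3-hydroxy-2-(4-methoxybenzoyl)benzoate, via open-chain enetrione 9 (not isolated), via cyclohexenone aldol adduct 10 (not isolated)
Conditions: TiCl4, CH2Cl2, −78 to 20 °C; then aq. HCl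
Reagents that add atoms: none
Why: TiCl4 chelates the 1,2-dicarbonyl unit of 8 and polarises its β-carbon; the terminal carbon of 5 (future C4), the most nucleophilic site of the diene, adds there in a Mukaiyama–Michael reaction and ethoxide is expelled, giving 9 with the new bond C4–C5. The remaining silyl enol ether carbon (future C2) then attacks the titanium-activated keto carbonyl (future C1) in an intramolecular Mukaiyama aldol reaction, a 6-(enolexo)-exo-trig closure that forms C1–C2 and gives 10; only the Z form of 9 can close, and the E form can reach it through the C4 enol or by reversible conjugate addition of chloride. Loss of water and enolisation of the C3 carbonyl then give the benzene ring, which is the driving force. The closest known reaction type is the TiCl4-mediated formal [3+3] cyclocondensation of 1,3-bis(silyloxy)-1,3-dienes with 3-alkoxy-2-en-1-ones, which gives salicylates from β-keto ester dienes and 2-acylphenols from diketone dienes. No stereocentre is set: the centres of 9 and 10 are erased on aromatisation. The step needs 1,4- before 1,2-attack on 8; this rests on the vinylogous ester character of the acceptor, on the soft terminal carbon of 5 and on mixing at −78 °C with slow warming. The benzyl ether should survive TiCl4 at low temperature, and the C3 phenol is released from its titanium chelate with the C8 ketone on acidic work-up.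

Step 6
Reactants: 11 methyl 4-(benzyloxy)-3-hydroxy-2-(4-methoxybenzoyl)benzoate
Product: 12 methyl 4-(benzyloxy)-3-methoxy-2-(4-methoxybenzoyl)benzoate
Conditions: MeI, K2CO3, DMF, 40 °C
Reagents that add atoms: iodomethane, CI
Why: Williamson O-methylation of the C3 phenol, which is acidified by the ortho aroyl group; the dipolar aprotic medium breaks its hydrogen bond to the ketone. The ether replaces the strongly para-directing C3 hydroxyl by a flanked, weaker methoxy donor, so that the later bromination is steered by the free C4 hydroxyl.

Step 7
Reactants: 12 methyl 4-(benzyloxy)-3-methoxy-2-(4-methoxybenzoyl)benzoate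
Product: 14 methyl 4-(benzyloxy)-3-methoxy-2-(4-methoxybenzyl)benzoate, via diarylmethanol 13 (not isolated)
Conditions: Et3SiH, TFA, CH2Cl2, 0 °C to rt
Reagents that add atoms: none
Why: Ionic hydrogenation (Kursanov–Parnes reduction): hydride transfer from the silane to the protonated ketone gives 13, which ionises in TFA to a diarylmethyl cation stabilised by the para-methoxy group and accepts a second hydride. No free alkoxide is formed, so lactonisation onto the C1 ester is disfavoured, and the benzyl ether, whose oxygen is para to the ester, should be only marginally acid-labile.

Step 8
Reactants: 14 methyl 4-(benzyloxy)-3-methoxy-2-(4-methoxybenzyl)benzoate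
Product: 15 methyl 4-hydroxy-3-methoxy-2-(4-methoxybenzyl)benzoate
Conditions: H2 (1 atm), Pd/C, EtOAc, rt
Reagents that add atoms: none
Why: Hydrogenolysis of the benzyl aryl ether under neutral conditions; the diarylmethane, ester and methyl ethers are inert, and the step is placed before any bromine is present.

Step 9
Reactants: 15 methyl 4-hydroxy-3-methoxy-2-(4-methoxybenzyl)benzoate
Product: 17 methyl 5-bromo-2-(3-bromo-4-methoxybenzyl)-4-hydroxy-3-methoxybenzoate, via ring A monobromide 16 (not isolated)
Conditions: NBS (2 equiv), MeCN, 0 °C to rt, dark
Reagents that add atoms: N-bromosuccinimide, O=C1CCC(=O)N1Br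
Why: Electrophilic aromatic bromination: the first equivalent enters at C5, the only free position ortho or para to the C4 hydroxyl, giving 16; the second enters ortho to the methoxy group of ring B, whose para position is blocked. The polar solvent and exclusion of light favour the ionic over the benzylic radical pathway; C6 is para only to the twisted, doubly flanked C3 methoxy group and ortho to the ester, and the second ortho position of the bromo-deactivated ring B is much less reactive.

Step 10
Reactants: 17 methyl 5-bromo-2-(3-bromo-4-methoxybenzyl)-4-hydroxy-3-methoxybenzoate
Product: 18 methyl 5-bromo-2-(3-bromo-4-hydroxybenzyl)-3,4-dihydroxybenzoate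
Conditions: BBr3, CH2Cl2, −78 to 0 °C; then H2O
Reagents that add atoms: none
Why: Lewis-acid ether cleavage: BBr3 coordinates each methoxy oxygen and bromide removes the methyl group by SN2 attack, with the C3 ether assisted by the neighbouring C4 borate. At or below 0 °C the methyl benzoate and the aryl bromides are expected to survive.

Step 11
Reactants: 18 methyl 5-bromo-2-(3-bromo-4-hydroxybenzyl)-3,4-dihydroxybenzoate
Product: 19 6-bromo-3-(3-bromo-4-hydroxybenzyl)-4-(hydroxymethyl)benzene-1,2-diol
Conditions: iBu2AlH (excess), THF, −78 to 0 °C; then aq. KNaC4H4O6
Reagents that add atoms: none
Why: The aluminium hydride first metalates the three phenols (hence the excess) and then reduces the ester to the benzylic alkoxide; aryl bromides are inert to this electrophilic hydride at or below 0 °C. The buffered tartrate work-up frees the aluminium-bound catechol without acid strong enough to ionise the para-hydroxybenzyl alcohol.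

## Compound list

1 | 4-methoxyacetophenone | CC(=O)c1ccc(OC)cc1 | starting material
2 | methyl 2-(benzyloxy)acetate | COC(=O)COCc1ccccc1 | starting material
3 | 4-(benzyloxy)-1-(4-methoxyphenyl)butane-1,3-dione | COc1ccc(cc1)C(=O)CC(=O)COCc1ccccc1 | intermediate
4 | (Z)-4-(benzyloxy)-1-(4-methoxyphenyl)-3-(trimethylsilyloxy)but-2-en-1-one | COc1ccc(cc1)C(=O)/C=C(\O[Si](C)(C)C)COCc1ccccc1 | intermediate
5 | 4-(benzyloxy)-1-(4-methoxyphenyl)-1,3-bis(trimethylsilyloxy)buta-1,3-diene (mixture of enol ether geometries, drawn without geometry) | COc1ccc(cc1)C(O[Si](C)(C)C)=CC(O[Si](C)(C)C)=COCc1ccccc1 | intermediate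
6 | ethyl vinyl ether | C=COCC | starting material
7 | methyl oxalyl chloride (methyl 2-chloro-2-oxoacetate) | COC(=O)C(=O)Cl | starting material
8 | methyl (E)-4-ethoxy-2-oxobut-3-enoate | CCO/C=C/C(=O)C(=O)OC | intermediate
9 | methyl (Z)-5-(benzyloxy)-8-(4-methoxyphenyl)-2,6,8-trioxooct-3-enoate (racemic; present as its silyl or titanium enolate, drawn as the neutral triketone) | COC(=O)C(=O)/C=C\C(OCc1ccccc1)C(=O)CC(=O)c1ccc(OC)cc1 | intermediate
10 | methyl 4-(benzyloxy)-1-hydroxy-2-(4-methoxybenzoyl)-3-oxocyclohex-5-ene-1-carboxylate (mixture of diastereomers, all centres lost on aromatisation) | COC(=O)C1(O)C=CC(OCc2ccccc2)C(=O)C1C(=O)c1ccc(OC)cc1 | intermediate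
11 | methyl 4-(benzyloxy)-3-hydroxy-2-(4-methoxybenzoyl)benzoate | COC(=O)c1ccc(OCc2ccccc2)c(O)c1C(=O)c1ccc(OC)cc1 | intermediate
12 | methyl 4-(benzyloxy)-3-methoxy-2-(4-methoxybenzoyl)benzoate | COC(=O)c1ccc(OCc2ccccc2)c(OC)c1C(=O)c1ccc(OC)cc1 | intermediate
13 | methyl 4-(benzyloxy)-2-[hydroxy(4-methoxyphenyl)methyl]-3-methoxybenzoate (racemic) | COC(=O)c1ccc(OCc2ccccc2)c(OC)c1C(O)c1ccc(OC)cc1 | intermediate
14 | methyl 4-(benzyloxy)-3-methoxy-2-(4-methoxybenzyl)benzoate | COC(=O)c1ccc(OCc2ccccc2)c(OC)c1Cc1ccc(OC)cc1 | intermediate
15 | methyl 4-hydroxy-3-methoxy-2-(4-methoxybenzyl)benzoate | COC(=O)c1ccc(O)c(OC)c1Cc1ccc(OC)cc1 | intermediate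
16 | methyl 5-bromo-4-hydroxy-3-methoxy-2-(4-methoxybenzyl)benzoate | COC(=O)c1cc(Br)c(O)c(OC)c1Cc1ccc(OC)cc1 | intermediate
17 | methyl 5-bromo-2-(3-bromo-4-methoxybenzyl)-4-hydroxy-3-methoxybenzoate | COC(=O)c1cc(Br)c(O)c(OC)c1Cc1ccc(OC)c(Br)c1 | intermediate
18 | methyl 5-bromo-2-(3-bromo-4-hydroxybenzyl)-3,4-dihydroxybenzoate | COC(=O)c1cc(Br)c(O)c(O)c1Cc1ccc(O)c(Br)c1 | intermediate
19 | 6-bromo-3-(3-bromo-4-hydroxybenzyl)-4-(hydroxymethyl)benzene-1,2-diol | OCc1cc(Br)c(O)c(O)c1Cc1ccc(O)c(Br)c1 | target

## Step count and least certain steps

Total step count: 11. Longest linear sequence: 10 steps (steps 1, 2, 3, 5, 6, 7, 8, 9, 10, 11); step 4 is a one-step branch.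

**Step 5 (key step).** What may go wrong: attack of the diene terminus on the keto carbonyl instead of the β-carbon, which would lead to the regioisomeric arene. Hydrolytic loss of the silyl groups of 5 or Lewis-acid cleavage of its benzyl enol ether before C–C bond formation is also possible. Fallback: it sets out from 3 and comes back at 11. The free diketone is annulated without silyl enol ethers or TiCl4 in a Robinson-type sequence that reverses the order of bond formation. Pyrrolidine/benzoic acid-catalysed Michael addition of the central carbon of 3 to commercial methyl (E)-4-oxobut-2-enoate, at the ester-bearing carbon β to the formyl group, should give methyl 3-[2-(benzyloxy)acetyl]-4-(4-methoxyphenyl)-4-oxo-2-(2-oxoethyl)butanoate F1 (bond C1–C2). TsOH in toluene at 80 °C should then effect intramolecular aldol condensation of the C4 methylene with the aldehyde to methyl 4-(benzyloxy)-2-(4-methoxybenzoyl)-3-oxocyclohex-4-ene-1-carboxylate F2 (bond C4–C5). DDQ in dioxane dehydrogenates F2 to 11. The regiochemistry then rests on two inherent preferences: the most acidic carbon is the Michael donor, and the aldehyde is the aldol acceptor. The weak point of this detour is reversible O-cyclisation of F1 to a hemiacetal.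

**Step 7.** What may go wrong: capture of the diarylmethyl cation by the neighbouring ester (lactonisation with loss of the ester methyl group), or stalling after the first hydride transfer at the crowded carbon. Partial acidolysis of the benzyl ether would be harmless, since step 8 removes it anyway. Fallback: it sets out from 12 and comes back at 15. The lactonisation is made the intended course. NaBH4 in MeOH/THF reduces the ketone, and the alkoxide closes on the ester to give 5-(benzyloxy)-4-methoxy-3-(4-methoxyphenyl)isobenzofuran-1(3H)-one F3. Hydrogenolysis (H2, Pd/C, AcOH, catalytic HClO4, 50 °C) cleaves the doubly benzylic lactone C–O bond and the benzyl ether together to give 4-hydroxy-3-methoxy-2-(4-methoxybenzyl)benzoic acid F4. Fischer esterification (MeOH, catalytic H2SO4, reflux) gives 15.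

**Step 9.** What may go wrong: the bromination of the ring B anisole may lag behind that of the ring A phenol, so that radical bromination at C8 or a third ring bromination competes. Fallback: it sets out from 15 and comes back at 18. The ring B bromine is introduced only after demethylation, when ring B is a free phenol and reacts at low temperature. One equivalent of NBS gives 16, which is now isolated. BBr3 gives methyl 5-bromo-3,4-dihydroxy-2-(4-hydroxybenzyl)benzoate F5. One equivalent of NBS at −40 °C brominates the para-alkylphenol ring ortho to its hydroxyl to give 18. The only free ring A position, C6, is para to the C3 hydroxyl but is flanked by the ester and the bromine and deactivated by both.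

**Step 11.** What may go wrong: incomplete reduction of an ester that is para to an aluminium phenoxide and surrounded by aluminium catecholates, and decomposition of the para-hydroxybenzyl alcohol through quinone methide formation if acid is needed to break the aluminium chelates. Fallback: it sets out from 17 and comes back at 19. The ester is reduced before demethylation. Treatment of 17, which has a single phenol and no catechol, with iBu2AlH gives 2-bromo-5-(3-bromo-4-methoxybenzyl)-4-(hydroxymethyl)-6-methoxyphenol F6. BBr3 cleaves both methyl ethers and exchanges the benzylic hydroxyl for bromide, giving 6-bromo-3-(3-bromo-4-hydroxybenzyl)-4-(bromomethyl)benzene-1,2-diol F7. Stirring F7 in aqueous acetone with NaHCO3 hydrolyses the labile para-hydroxybenzyl bromide to 19 under near-neutral, aluminium-free conditions.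

## Further compounds

F1 | step 5 | methyl 3-[2-(benzyloxy)acetyl]-4-(4-methoxyphenyl)-4-oxo-2-(2-oxoethyl)butanoate (mixture of diastereomers) | COC(=O)C(CC=O)C(C(=O)COCc1ccccc1)C(=O)c1ccc(OC)cc1
F2 | step 5 | methyl 4-(benzyloxy)-2-(4-methoxybenzoyl)-3-oxocyclohex-4-ene-1-carboxylate (mixture of diastereomers) | COC(=O)C1CC=C(OCc2ccccc2)C(=O)C1C(=O)c1ccc(OC)cc1
F3 | step 7 | 5-(benzyloxy)-4-methoxy-3-(4-methoxyphenyl)isobenzofuran-1(3H)-one (racemic) | O=C1OC(c2ccc(OC)cc2)c2c1ccc(OCc1ccccc1)c2OC
F4 | step 7 | 4-hydroxy-3-methoxy-2-(4-methoxybenzyl)benzoic acid | OC(=O)c1ccc(O)c(OC)c1Cc1ccc(OC)cc1
F5 | step 9 | methyl 5-bromo-3,4-dihydroxy-2-(4-hydroxybenzyl)benzoate | COC(=O)c1cc(Br)c(O)c(O)c1Cc1ccc(O)cc1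
F6 | step 11 | 2-bromo-5-(3-bromo-4-methoxybenzyl)-4-(hydroxymethyl)-6-methoxyphenol | OCc1cc(Br)c(O)c(OC)c1Cc1ccc(OC)c(Br)c1
F7 | step 11 | 6-bromo-3-(3-bromo-4-hydroxybenzyl)-4-(bromomethyl)benzene-1,2-diol | BrCc1cc(Br)c(O)c(O)c1Cc1ccc(O)c(Br)c1
A1 | alternative 1 | N-tert-butyl-3-(3-bromo-4-methoxyphenyl)-5-isopropoxy-4-methoxy-3H-isobenzofuran-1-imine (racemic) | CC(C)(C)N=C1OC(c2ccc(OC)c(Br)c2)c3c1ccc(OC(C)C)c3OC
A2 | alternative 1 | 4-isopropoxy-3-methoxy-2-(trimethylsilyl)phenyl trifluoromethanesulfonate | CC(C)Oc1ccc(OS(=O)(=O)C(F)(F)F)c([Si](C)(C)C)c1OC
A3 | alternative 1 | 3-bromo-4-methoxybenzaldehyde | COc1ccc(C=O)cc1Br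
A4 | alternative 1 | tert-butyl isocyanide | CC(C)(C)[N+]#[C-]
A5 | alternative 1 | 3-(3-bromo-4-methoxyphenyl)-5-isopropoxy-4-methoxyisobenzofuran-1(3H)-one (racemic) | O=C1OC(c2ccc(OC)c(Br)c2)c2c1ccc(OC(C)C)c2OC
A6 | alternative 2 | methyl 5-bromo-3,4-dimethoxy-2-[(4-oxocyclohex-2-en-1-yl)methyl]benzoate (racemic) | COC(=O)c1cc(Br)c(OC)c(OC)c1CC1C=CC(=O)CC1
A7 | alternative 2 | methyl 5-bromo-3,4-dimethoxy-2-(3-oxopropyl)benzoate | COC(=O)c1cc(Br)c(OC)c(OC)c1CCC=O
A8 | alternative 2 | methyl vinyl ketone | CC(=O)C=C
A9 | alternative 3 | 4-(tert-butyldimethylsilyloxy)-3-methoxy-2-(4-methoxybenzyl)phenol | Oc1ccc(O[Si](C)(C)C(C)(C)C)c(OC)c1Cc1ccc(OC)cc1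
A10 | alternative 3 | 4-(tert-butyldimethylsilyloxy)-3-methoxy-2-(4-methoxybenzyl)-4-vinylcyclobut-2-en-1-one (racemic) | O=C1C(Cc2ccc(OC)cc2)=C(OC)C1(O[Si](C)(C)C(C)(C)C)C=C
A11 | alternative 3 | dimethyl squarate (3,4-dimethoxycyclobut-3-ene-1,2-dione) | COC1=C(OC)C(=O)C1=O
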